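**Retrosynthetic overview**

1. The quinone (ring B) is unmasked last: O-methylation of a C8 phenol, acid removal of three methoxymethyl (MOM) groups, then Ag2O oxidation of the ring B hydroquinone.
2. Feature: in ring A (chroman numbering O1, C2, C3, C4, C4a, C5–C8, C8a) the ring oxygen O1 on C8a and the methoxy oxygen on C8 sit on neighbouring carbons beside the C7 oxygen, so both C–O bonds can be traced back to an aryne across C8–C8a.
3. Key disconnection: O1–C8a (closing ring C, the only ring built) and C8–O, from an open-chain (S)-2,3-diarylpropan-1-ol with bromine on the future C8a; the tethered alkoxide adds to the aryne and the C8 anion is borylated and oxidised.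
4. The propanol comes from an Evans alkylation (C3–C4 bond and the C3 stereocentre) of the ring B arylacetyl oxazolidinone with the ring A benzylic bromide, followed by reductive removal of the auxiliary.
5. The ring B acid comes from 2,3-dimethoxyphenol (quinone, hydroquinone, bis-acetal, ortho-lithiation/ethylene oxide, oxidation) and the ring A bromide from 6-bromovanillin; rings A and B are bought as arenes.

Key step: step 12

Remark: C3 of the target is read from the SMILES as S (C2 > ring B carbon > C4 > H); 2,3-dimethoxyphenol, 6-bromovanillin and (4S)-4-benzyl-1,3-oxazolidin-2-one are taken as purchased.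

**Route**

Step 1
Reactants: 1 2,3-dimethoxyphenol
Product: 2 2,3-dimethoxy-1,4-benzoquinone
Conditions: (KSO3)2NO, KH2PO4, H2O/acetone, 0 °C → rt
Reagents that add atoms: potassium nitrosodisulfonate, [K+].[K+].[O]N(S(=O)(=O)[O-])S(=O)(=O)[O-]
Why: Teuber oxidation converts a phenol with a free para position into the para-quinone, and here the position para to the hydroxyl is unsubstituted.

Step 2
Reactants: 2 2,3-dimethoxy-1,4-benzoquinone
Product: 3 2,3-dimethoxybenzene-1,4-diol
Conditions: Na2S2O4, H2O/EtOAc, rt, under argon
Reagents that add atoms: none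
Why: Dithionite reduction of a quinone to its hydroquinone is fast in a two-phase system, and the product is used at once to limit re-oxidation by air.

Step 3
Reactants: 3 2,3-dimethoxybenzene-1,4-diol
Product: 4 2,3-dimethoxy-1,4-bis(methoxymethoxy)benzene
Conditions: NaH, MOMCl, DMF, 0 °C → rt
Reagents that add atoms: chloromethyl methyl ether (MOMCl), COCCl
Why: Williamson-type O-alkylation of the bis-phenoxide gives two acetals that later direct lithiation and come off with acid.

Step 4
Reactants: 4 2,3-dimethoxy-1,4-bis(methoxymethoxy)benzene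
Product: 6 2-[3,4-dimethoxy-2,5-bis(methoxymethoxy)phenyl]ethan-1-ol, via ortho-aryllithium 5 (not isolated)
Conditions: n-BuLi, THF, 0 °C; ethylene oxide, −78 °C → rt; H2O
Reagents that add atoms: ethylene oxide, C1CO1
Why: Directed ortho-metalation places lithium beside a methoxymethoxy group (the two free ring positions are equivalent by symmetry), and the aryllithium opens the epoxide by SN2 attack.

Step 5
Reactants: 6 2-[3,4-dimethoxy-2,5-bis(methoxymethoxy)phenyl]ethan-1-ol
Product: 7 [3,4-dimethoxy-2,5-bis(methoxymethoxy)phenyl]acetic acid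
Conditions: TEMPO (cat.), NaOCl (cat.), NaClO2, MeCN/phosphate buffer (pH 6.7), 35 °C
Reagents that add atoms: sodium chlorite, [Na+].[O-]Cl=O
Why: TEMPO-catalysed oxidation with NaClO2 as terminal oxidant takes the primary alcohol through the aldehyde to the acid at near-neutral pH, which spares the acetals and keeps ring chlorination low.

Step 6
Reactants: 7 [3,4-dimethoxy-2,5-bis(methoxymethoxy)phenyl]acetic acid; 8 (4S)-4-benzyl-1,3-oxazolidin-2-one
Product: 10 (4S)-4-benzyl-3-{[3,4-dimethoxy-2,5-bis(methoxymethoxy)phenyl]acetyl}-1,3-oxazolidin-2-one, via mixed pivalic anhydride 9 (not isolated)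
Conditions: t-BuCOCl, Et3N, THF, −20 °C; then 8, LiCl, −20 °C → rt
Reagents that add atoms: none
Why: N-acylation of the oxazolidinone through the mixed pivalic anhydride is an acid-free way to make the imide and avoids an acid chloride that would threaten the ortho acetal.

Step 7
Reactants: 11 6-bromovanillin (2-bromo-4-hydroxy-5-methoxybenzaldehyde)
Product: 12 2-bromo-5-methoxy-4-(methoxymethoxy)benzaldehyde
Conditions: MOMCl, i-Pr2NEt, CH2Cl2, 0 °C → rt
Reagents that add atoms: chloromethyl methyl ether (MOMCl), COCCl
Why: O-alkylation of the acidic para-formyl phenol installs the acetal that later acidifies the neighbouring ring hydrogen and steers the aryne addition.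

Step 8
Reactants: 12 2-bromo-5-methoxy-4-(methoxymethoxy)benzaldehyde
Product: 13 [2-bromo-5-methoxy-4-(methoxymethoxy)phenyl]methanol
Conditions: NaBH4, MeOH, 0 °C
Reagents that add atoms: none
Why: Borohydride reduction of the aromatic aldehyde leaves the aryl bromide and the acetal untouched.

Step 9
Reactants: 13 [2-bromo-5-methoxy-4-(methoxymethoxy)phenyl]methanol
Product: 14 1-bromo-2-(bromomethyl)-4-methoxy-5-(methoxymethoxy)benzene
Conditions: CBr4, PPh3, CH2Cl2, 0 °C; used directly
Reagents that add atoms: carbon tetrabromide, BrC(Br)(Br)Br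
Why: The Appel reaction converts the benzylic alcohol into the bromide under neutral conditions, so the acid-sensitive acetal survives.

Step 10
Reactants: 10 (4S)-4-benzyl-3-{[3,4-dimethoxy-2,5-bis(methoxymethoxy)phenyl]acetyl}-1,3-oxazolidin-2-one; 14 1-bromo-2-(bromomethyl)-4-methoxy-5-(methoxymethoxy)benzene
Product: 16 (4S)-4-benzyl-3-{(2S)-3-[2-bromo-5-methoxy-4-(methoxymethoxy)phenyl]-2-[3,4-dimethoxy-2,5-bis(methoxymethoxy)phenyl]propanoyl}-1,3-oxazolidin-2-one, via sodium Z-enolate 15 (not isolated)
Conditions: NaN(SiMe3)2, THF, −78 °C; then 14, −78 → −30 °C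
Reagents that add atoms: none
Why: In this Evans alkylation the chelated Z-enolate is shielded on one face by the benzyl group of the (4S)-auxiliary, so the benzylic bromide adds to the opposite face and sets the new centre (the future C3) as S, while the silylamide base is too weak to metalate the bromoarene.

Step 11
Reactants: 16 the alkylated imide from step 10
Product: 17 (2S)-3-[2-bromo-5-methoxy-4-(methoxymethoxy)phenyl]-2-[3,4-dimethoxy-2,5-bis(methoxymethoxy)phenyl]propan-1-ol
Conditions: LiBH4, MeOH, THF, 0 °C
Reagents that add atoms: none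
Why: Reductive cleavage of the N-acyl oxazolidinone with LiBH4 should give the primary alcohol without epimerising the α-aryl centre or reducing the aryl bromide, and the auxiliary is recovered.

Step 12
Reactants: 17 (2S)-3-[2-bromo-5-methoxy-4-(methoxymethoxy)phenyl]-2-[3,4-dimethoxy-2,5-bis(methoxymethoxy)phenyl]propan-1-ol
Product: 22 (3S)-3-[3,4-dimethoxy-2,5-bis(methoxymethoxy)phenyl]-6-methoxy-7-(methoxymethoxy)-3,4-dihydro-2H-chromen-8-ol, via lithiated bromoarene alkoxide 18 (not isolated), via aryne alkoxide 19 (not isolated), via C8-lithiochroman 20 (not isolated), via aryl trimethoxyborate 21 (not isolated)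
Conditions: lithium 2,2,6,6-tetramethylpiperidide (LiTMP, 2.5 equiv), THF, −78 → 0 °C; B(OMe)3, −78 °C → rt; 30% H2O2, AcOH, 0 °C → rt
Reagents that add atoms: hydrogen peroxide, OO
Why: This is an anionic aryne cyclisation of a tethered alkoxide with electrophilic trapping: LiTMP forms the lithium alkoxide and then removes the only hydrogen ortho to bromine, the future C8–H, which is acidified by both the bromine and the C7 methoxymethoxy group, and on warming the aryllithium loses LiBr to give the aryne across C8–C8a. The alkoxide adds in the ring plane to C8a, forming O1–C8a and closing ring C as a six-membered ring in a 6-exo mode (the carbanion ends up outside the new ring), while C8 is out of reach of the three-atom tether. Electronics point the same way, because nucleophiles add to a 3-alkoxyaryne at the carbon remote from the oxygen, so the charge develops at C8 where it is stabilised by the C7 oxygen and O1 and chelated by the acetal. This C8 aryllithium is captured by B(OMe)3 and the arylborate is oxidised by H2O2 with aryl migration from boron to oxygen, the usual way from an aryllithium to a phenol. No stereocentre is formed, and the benzylic hydrogen at the existing centre is not acidic enough for the amide base at or below 0 °C, so the S configuration is carried through. The selectivity needed is metalation at C8 and not at the ring B hydrogen beside an acetal, which the bromine secures by making C8–H the most acidic site, helped by keeping the base to a small excess.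

Step 13
Reactants: 22 the C8 phenol from step 12
Product: 23 (3S)-3-[3,4-dimethoxy-2,5-bis(methoxymethoxy)phenyl]-6,8-dimethoxy-7-(methoxymethoxy)-3,4-dihydro-2H-chromene
Conditions: MeI, K2CO3, DMF, rt
Reagents that add atoms: iodomethane, CI
Why: Williamson O-methylation of the only free hydroxyl under carbonate conditions that the acetals tolerate.

Step 14
Reactants: 23 the C8 methyl ether from step 13
Product: 24 5-[(3S)-7-hydroxy-6,8-dimethoxy-3,4-dihydro-2H-chromen-3-yl]-2,3-dimethoxybenzene-1,4-diol
Conditions: HCl, MeOH, 50 °C, under argon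
Reagents that add atoms: none
Why: Acid-catalysed acetal exchange with methanol removes all three methoxymethyl groups while the aryl methyl ethers and the chroman ether are stable, and air is excluded to keep the hydroquinone reduced.

Step 15
Reactants: 24 the hydroquinone triol from step 14
Product: 25 5-[(3S)-7-hydroxy-6,8-dimethoxy-3,4-dihydro-2H-chromen-3-yl]-2,3-dimethoxycyclohexa-2,5-diene-1,4-dione (target)
Conditions: Ag2O (slight excess), Na2SO4, Et2O/CH2Cl2, 0 °C, short reaction time
Reagents that add atoms: none
Why: Ag2O dehydrogenation of a hydroquinone to the para-quinone is fast at low temperature, whereas the ring A monophenol is much harder to oxidise and should be left alone with limited oxidant; no base is present, so C3 is not epimerised.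

**Compound list**

1 | 2,3-dimethoxyphenol | COc1cccc(O)c1OC | starting material
2 | 2,3-dimethoxy-1,4-benzoquinone | COC1=C(OC)C(=O)C=CC1=O | intermediate
3 | 2,3-dimethoxybenzene-1,4-diol | COc1c(O)ccc(O)c1OC | intermediate
4 | 2,3-dimethoxy-1,4-bis(methoxymethoxy)benzene | COCOc1ccc(OCOC)c(OC)c1OC | intermediate
5 | [3,4-dimethoxy-2,5-bis(methoxymethoxy)phenyl]lithium (formed in the flask, not isolated) | [Li]c1cc(OCOC)c(OC)c(OC)c1OCOC | intermediate
6 | 2-[3,4-dimethoxy-2,5-bis(methoxymethoxy)phenyl]ethan-1-ol | COCOc1cc(CCO)c(OCOC)c(OC)c1OC | intermediate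
7 | [3,4-dimethoxy-2,5-bis(methoxymethoxy)phenyl]acetic acid | COCOc1cc(CC(=O)O)c(OCOC)c(OC)c1OC | intermediate
8 | (4S)-4-benzyl-1,3-oxazolidin-2-one | O=C1N[C@@H](Cc2ccccc2)CO1 | starting material
9 | mixed anhydride of 7 with pivalic acid (formed in the flask, not isolated) | COCOc1cc(CC(=O)OC(=O)C(C)(C)C)c(OCOC)c(OC)c1OC | intermediate
10 | (4S)-4-benzyl-3-{[3,4-dimethoxy-2,5-bis(methoxymethoxy)phenyl]acetyl}-1,3-oxazolidin-2-one | COCOc1cc(CC(=O)N2[C@@H](Cc3ccccc3)COC2=O)c(OCOC)c(OC)c1OC | intermediate
11 | 6-bromovanillin (2-bromo-4-hydroxy-5-methoxybenzaldehyde) | COc1cc(C=O)c(Br)cc1O | starting material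
12 | 2-bromo-5-methoxy-4-(methoxymethoxy)benzaldehyde | COCOc1cc(Br)c(C=O)cc1OC | intermediate
13 | [2-bromo-5-methoxy-4-(methoxymethoxy)phenyl]methanol | COCOc1cc(Br)c(CO)cc1OC | intermediate
14 | 1-bromo-2-(bromomethyl)-4-methoxy-5-(methoxymethoxy)benzene | COCOc1cc(Br)c(CBr)cc1OC | intermediate
15 | sodium Z-enolate of imide 10 (formed in the flask, not isolated) | COCOc1cc(/C=C(\[O-])N2[C@@H](Cc3ccccc3)COC2=O)c(OCOC)c(OC)c1OC.[Na+] | intermediate
16 | (4S)-4-benzyl-3-{(2S)-3-[2-bromo-5-methoxy-4-(methoxymethoxy)phenyl]-2-[3,4-dimethoxy-2,5-bis(methoxymethoxy)phenyl]propanoyl}-1,3-oxazolidin-2-one | COCOc1cc([C@H](Cc2cc(OC)c(OCOC)cc2Br)C(=O)N2[C@@H](Cc3ccccc3)COC2=O)c(OCOC)c(OC)c1OC | intermediate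
17 | (2S)-3-[2-bromo-5-methoxy-4-(methoxymethoxy)phenyl]-2-[3,4-dimethoxy-2,5-bis(methoxymethoxy)phenyl]propan-1-ol | COc1c(OC)c(OCOC)c([C@@H](CO)Cc2cc(OC)c(OCOC)cc2Br)cc1OCOC | intermediate
18 | lithium alkoxide of 17, lithiated on ring A at the carbon between Br and the methoxymethoxy group (formed in the flask, not isolated) | [Li+].[O-]C[C@@H](Cc1cc(OC)c(OCOC)c([Li])c1Br)c1cc(OCOC)c(OC)c(OC)c1OCOC | intermediate
19 | lithium alkoxide carrying the ring A aryne across the future C8–C8a (formed in the flask, not isolated) | [Li+].[O-]C[C@@H](CC1=CC(OC)=C(OCOC)C#C1)c1cc(OCOC)c(OC)c(OC)c1OCOC | intermediate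
20 | (3S)-3-[3,4-dimethoxy-2,5-bis(methoxymethoxy)phenyl]-8-lithio-6-methoxy-7-(methoxymethoxy)-3,4-dihydro-2H-chromene (formed in the flask, not isolated) | COc1c(OC)c(OCOC)c([C@H]2COc3c(cc(OC)c(OCOC)c3[Li])C2)cc1OCOC | intermediate
21 | lithium trimethoxyborate of the chroman at C8 (formed in the flask, not isolated) | COc1c(OC)c(OCOC)c([C@H]2COc3c(cc(OC)c(OCOC)c3[B-](OC)(OC)OC)C2)cc1OCOC.[Li+] | intermediate
22 | (3S)-3-[3,4-dimethoxy-2,5-bis(methoxymethoxy)phenyl]-6-methoxy-7-(methoxymethoxy)-3,4-dihydro-2H-chromen-8-ol | COc1c(OC)c(OCOC)c([C@H]2COc3c(cc(OC)c(OCOC)c3O)C2)cc1OCOC | intermediate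
23 | (3S)-3-[3,4-dimethoxy-2,5-bis(methoxymethoxy)phenyl]-6,8-dimethoxy-7-(methoxymethoxy)-3,4-dihydro-2H-chromene | COc1c(OC)c(OCOC)c([C@H]2COc3c(cc(OC)c(OCOC)c3OC)C2)cc1OCOC | intermediate
24 | 5-[(3S)-7-hydroxy-6,8-dimethoxy-3,4-dihydro-2H-chromen-3-yl]-2,3-dimethoxybenzene-1,4-diol | COc1c(OC)c(O)c([C@H]2COc3c(cc(OC)c(O)c3OC)C2)cc1O | intermediate
25 | 5-[(3S)-7-hydroxy-6,8-dimethoxy-3,4-dihydro-2H-chromen-3-yl]-2,3-dimethoxycyclohexa-2,5-diene-1,4-dione (CNP0121136.1) | COC1=C(OC)C(=O)C([C@H]2COc3c(cc(OC)c(O)c3OC)C2)=CC1=O | target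

**Step count**

Total: 15 steps. Longest linear sequence: 12 steps (steps 1–6, then 10–15); the ring A branch (steps 7–9) joins at step 10.

**Steps most likely to fail, with fallbacks**

Step 12. The aryne may be consumed by the amide base or by another aryllithium before the tethered alkoxide reaches it, or metalation may spread to ring B so that boron and oxygen end up on the wrong carbon. The fallback separates ring closure from C8 oxygenation and sets out from 17. A palladium-catalysed intramolecular aryl ether formation between the aryl bromide and the primary alcohol (Pd(OAc)2, 2-(di-tert-butylphosphino)-1,1'-binaphthyl, Cs2CO3, toluene, 70 °C) should close ring C through the same O1–C8a bond. This should give (3S)-3-[3,4-dimethoxy-2,5-bis(methoxymethoxy)phenyl]-6-methoxy-7-(methoxymethoxy)-3,4-dihydro-2H-chromene F1. Directed ortho-metalation of F1 with n-BuLi and TMEDA in THF should then take place at C8, the one ring hydrogen flanked by two oxygens (O1 and the C7 acetal). That gives the aryllithium 20, where the route is rejoined; B(OMe)3 and H2O2/AcOH as in step 12 lead to 22.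

Step 10. The stabilised, hindered arylacetyl enolate may alkylate incompletely, facial selectivity may be eroded, or the acidic α-aryl centre may epimerise. The fallback sets the stereocentre by resolution in place of auxiliary control and sets out from 7. Methylation (MeI, K2CO3, DMF) gives methyl [3,4-dimethoxy-2,5-bis(methoxymethoxy)phenyl]acetate F2. Enolisation with LiN(SiMe3)2 in THF at −78 °C and alkylation with 14 gives racemic methyl 3-[2-bromo-5-methoxy-4-(methoxymethoxy)phenyl]-2-[3,4-dimethoxy-2,5-bis(methoxymethoxy)phenyl]propanoate F3. LiBH4 reduction gives racemic 3-[2-bromo-5-methoxy-4-(methoxymethoxy)phenyl]-2-[3,4-dimethoxy-2,5-bis(methoxymethoxy)phenyl]propan-1-ol F4. Preparative chromatography on a chiral stationary phase separates F4 into 17, where the route is rejoined, and its enantiomer (2R)-3-[2-bromo-5-methoxy-4-(methoxymethoxy)phenyl]-2-[3,4-dimethoxy-2,5-bis(methoxymethoxy)phenyl]propan-1-ol F5, which is set aside.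

Step 15. Oxidation may not stop at the hydroquinone: the ring A 2,6-dimethoxyphenol unit could be dehydrogenated at the Ag2O surface towards a para-quinone methide at C4 or coupled oxidatively. The fallback replaces the metal oxide by a thermodynamically controlled hydrogen transfer and sets out from 24. Treatment with 1,4-benzoquinone (excess, CH2Cl2, rt) should oxidise only the more easily oxidised 2,3-dimethoxyhydroquinone ring, since benzoquinone cannot oxidise a monophenol. The by-product benzene-1,4-diol is washed out with water and the route is rejoined at 25; no new compound is made on this way (F0).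

**Further compounds**

F1 | step 12 | (3S)-3-[3,4-dimethoxy-2,5-bis(methoxymethoxy)phenyl]-6-methoxy-7-(methoxymethoxy)-3,4-dihydro-2H-chromene | COc1c(OC)c(OCOC)c([C@H]2COc3cc(OCOC)c(OC)cc3C2)cc1OCOC
F2 | step 10 | methyl [3,4-dimethoxy-2,5-bis(methoxymethoxy)phenyl]acetate | COCOc1cc(CC(=O)OC)c(OCOC)c(OC)c1OC
F3 | step 10 | racemic methyl 3-[2-bromo-5-methoxy-4-(methoxymethoxy)phenyl]-2-[3,4-dimethoxy-2,5-bis(methoxymethoxy)phenyl]propanoate | COCOc1cc(C(Cc2cc(OC)c(OCOC)cc2Br)C(=O)OC)c(OCOC)c(OC)c1OC
F4 | step 10 | racemic 3-[2-bromo-5-methoxy-4-(methoxymethoxy)phenyl]-2-[3,4-dimethoxy-2,5-bis(methoxymethoxy)phenyl]propan-1-ol | COc1c(OC)c(OCOC)c(C(CO)Cc2cc(OC)c(OCOC)cc2Br)cc1OCOC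
F5 | step 10 | (2R)-3-[2-bromo-5-methoxy-4-(methoxymethoxy)phenyl]-2-[3,4-dimethoxy-2,5-bis(methoxymethoxy)phenyl]propan-1-ol | COc1c(OC)c(OCOC)c([C@H](CO)Cc2cc(OC)c(OCOC)cc2Br)cc1OCOC
F0 | step 15 | none | none
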